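The route rests on disconnecting the bond between the benzylic CH2 of one guaiacyl ring and the CH(CH2OH) methine, C3 of the butanetriol chain. The key step is a Fráter–Seebach alkylation: the dilithium alkoxide-enolate of a diisopropyl (S)-2-benzylmalate, which already carries the quaternary carbinol C2 and the other aryl ring, is benzylated by 4-(benzyloxy)-3-methoxybenzyl bromide, forming this bond and the C3 stereocentre in one operation. It exploits the 1,3-relationship between the tertiary hydroxyl on C2 and the oxygen on C4, with C3 as the enolate carbon between them. The precursor arises from (S)-malic acid by self-regeneration of its stereocentre; LiAlH4 reduction and hydrogenolysis finish the synthesis.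

Key step: step 5

Remark: chain atoms are numbered as in butane-1,2,4-triol (C2 bears the tertiary hydroxyl, C3 is the methine); the target as drawn is (2S,3S), and both phenols are carried as benzyl ethers.

Step 1
Reactants: 1 4-(benzyloxy)-3-methoxybenzyl alcohol
Product: 2 4-(benzyloxy)-3-methoxybenzyl bromide
Conditions: PBr3 (0.4 equiv), Et2O, 0 °C
Reagents that add atoms: phosphorus tribromide, BrP(Br)Br
Why: Alcohol-to-bromide substitution with PBr3 should proceed by SN2 displacement of the intermediate bromophosphite at the primary benzylic carbon; no stereocentre is involved.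

Step 2
Reactants: 3 (S)-malic acid
Product: 4 2-[(2S,4S)-2-tert-butyl-5-oxo-1,3-dioxolan-4-yl]acetic acid (cis)
Conditions: t-BuCHO, p-TsOH (cat.), H2SO4 (cat.), pentane, reflux, Dean–Stark; recrystallisation
Reagents that add atoms: pivalaldehyde, CC(C)(C)C=O
Why: Acid-catalysed acetalisation of the α-hydroxy acid (dioxolanone formation for self-regeneration of stereocentres) is reversible, so the new acetal centre should settle cis to the CH2CO2H group under thermodynamic control and the cis isomer is purified by crystallisation.

Step 3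
Reactants: 4 2-[(2S,4S)-2-tert-butyl-5-oxo-1,3-dioxolan-4-yl]acetic acid; 2 4-(benzyloxy)-3-methoxybenzyl bromide
Product: 6 2-[(2S,4S)-4-[4-(benzyloxy)-3-methoxybenzyl]-2-tert-butyl-5-oxo-1,3-dioxolan-4-yl]acetic acid, via dilithium carboxylate-enolate 5 (not isolated)
Conditions: LiN(SiMe3)2 (2.1 equiv), THF, -78 °C; then 2, -78 → -20 °C; 1 M HCl
Reagents that add atoms: none
Why: Enolate alkylation in the sense of the Seebach self-regeneration of stereocentres: the trigonal ring carbon of the carboxylate-enolate should be benzylated on the face opposite the tert-butyl group, so the benzyl group takes the place of the former hydrogen and the quaternary carbinol centre keeps the (S) sense of malic acid.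

Step 4
Reactants: 6 2-[(2S,4S)-4-[4-(benzyloxy)-3-methoxybenzyl]-2-tert-butyl-5-oxo-1,3-dioxolan-4-yl]acetic acid
Product: 7 diisopropyl (2S)-2-[4-(benzyloxy)-3-methoxybenzyl]-2-hydroxybutanedioate
Conditions: i-PrOH, H2SO4 (cat.), reflux
Reagents that add atoms: propan-2-ol, CC(C)O
Why: Acid-catalysed alcoholysis of the acylal together with Fischer esterification of the free acid should release pivalaldehyde and give the diester without breaking any bond at the quaternary carbinol carbon, so its configuration is retained.

Step 5
Reactants: 7 diisopropyl (2S)-2-[4-(benzyloxy)-3-methoxybenzyl]-2-hydroxybutanedioate; 2 4-(benzyloxy)-3-methoxybenzyl bromide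
Product: 9 diisopropyl (2S,3R)-2,3-bis[4-(benzyloxy)-3-methoxybenzyl]-2-hydroxybutanedioate, via dilithium alkoxide-enolate 8 (not isolated)
Conditions: LiN(SiMe3)2 (2.3 equiv), THF, -78 → -20 °C; then 2, -78 → -10 °C; 1 M HCl
Reagents that add atoms: none
Why: LiN(SiMe3)2 deprotonates the tertiary hydroxyl and then the only enolisable position, the C3 methylene, to give a dilithium alkoxide-enolate in which lithium bridges the alkoxide and enolate oxygens in a six-membered chelate, and the enolate carbon displaces bromide from 2 in an SN2 reaction. The closest known reaction type is the Fráter–Seebach alkylation of β-hydroxy ester dianions, known for malates and 2-alkylmalates. No ring is closed. The new C3 stereocentre is controlled by the C2 carbinol centre held in the chelate: the bromide should approach the enolate face anti to the lithium-coordinated isopropyl ester on C2, that is syn to the CH2Ar group, which gives the (2S,3R) diester. The step needs C- over O-alkylation and a single enolate, secured by the hindered tertiary alkoxide, by the absence of α-hydrogens at the C1 ester and by the bulky isopropyl esters, which should also suppress Claisen self-condensation.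

Step 6
Reactants: 9 diisopropyl (2S,3R)-2,3-bis[4-(benzyloxy)-3-methoxybenzyl]-2-hydroxybutanedioate
Product: 10 (2S,3S)-2,3-bis[4-(benzyloxy)-3-methoxybenzyl]butane-1,2,4-triol
Conditions: LiAlH4, THF, 0 °C → rt; Fieser work-up
Reagents that add atoms: none
Why: Hydride reduction of both isopropyl esters by LiAlH4 should give the two primary alcohols without touching either stereocentre or the benzyl ethers (the descriptor at C3 changes from R to S only through the priority change).

Step 7
Reactants: 10 (2S,3S)-2,3-bis[4-(benzyloxy)-3-methoxybenzyl]butane-1,2,4-triol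
Product: 11 (-)-carinol, (2S,3S)-2,3-bis(4-hydroxy-3-methoxybenzyl)butane-1,2,4-triol
Conditions: H2 (1 atm), 10% Pd/C, MeOH–EtOAc, rt
Reagents that add atoms: none
Why: Catalytic hydrogenolysis should cleave only the two benzylic C–O bonds of the aryl benzyl ethers, since no aliphatic hydroxyl is benzylic, so both stereocentres are unchanged.

Compound list
1 | 4-(benzyloxy)-3-methoxybenzyl alcohol | COc1cc(CO)ccc1OCc1ccccc1 | starting material
2 | 4-(benzyloxy)-3-methoxybenzyl bromide | COc1cc(CBr)ccc1OCc1ccccc1 | intermediate
3 | (S)-malic acid | O[C@@H](CC(=O)O)C(=O)O | starting material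
4 | 2-[(2S,4S)-2-tert-butyl-5-oxo-1,3-dioxolan-4-yl]acetic acid | OC(=O)C[C@@H]1O[C@H](C(C)(C)C)OC1=O | intermediate
5 | dilithium carboxylate-enolate of 4 (lithium 2-[(2S)-2-tert-butyl-5-(lithiooxy)-1,3-dioxol-4-yl]acetate) | [Li]OC(=O)CC1=C(O[Li])O[C@@H](C(C)(C)C)O1 | intermediate
6 | 2-[(2S,4S)-4-[4-(benzyloxy)-3-methoxybenzyl]-2-tert-butyl-5-oxo-1,3-dioxolan-4-yl]acetic acid | OC(=O)C[C@]1(Cc2ccc(OCc3ccccc3)c(OC)c2)O[C@H](C(C)(C)C)OC1=O | intermediate
7 | diisopropyl (2S)-2-[4-(benzyloxy)-3-methoxybenzyl]-2-hydroxybutanedioate | CC(C)OC(=O)C[C@@](Cc1ccc(OCc2ccccc2)c(OC)c1)(C(=O)OC(C)C)O | intermediate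
8 | dilithium alkoxide-enolate of 7 (chelated, OLi cis to C2) | [Li]O/C(OC(C)C)=C\[C@@](O[Li])(Cc1ccc(OCc2ccccc2)c(OC)c1)C(=O)OC(C)C | intermediate
9 | diisopropyl (2S,3R)-2,3-bis[4-(benzyloxy)-3-methoxybenzyl]-2-hydroxybutanedioate | COc1cc(C[C@@H](C(=O)OC(C)C)[C@](O)(C(=O)OC(C)C)Cc2ccc(OCc3ccccc3)c(OC)c2)ccc1OCc1ccccc1 | intermediate
10 | (2S,3S)-2,3-bis[4-(benzyloxy)-3-methoxybenzyl]butane-1,2,4-triol | COc1cc(C[C@@H](CO)[C@](O)(CO)Cc2ccc(OCc3ccccc3)c(OC)c2)ccc1OCc1ccccc1 | intermediate
11 | (-)-carinol, (2S,3S)-2,3-bis(4-hydroxy-3-methoxybenzyl)butane-1,2,4-triol | COc1cc(C[C@@H](CO)[C@](O)(CO)Cc2ccc(O)c(OC)c2)ccc1O | target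

Total step count: 7. Longest linear sequence: 6 steps (3 → 11, steps 2 to 7); step 1 supplies bromide 2, which is used in steps 3 and 5.

Steps most likely to fail

Step 5. The two substituents on the carbinol carbon of the chelated dianion are of similar size, so facial selectivity may be poor, and the tertiary lithium alkoxide may undergo retro-aldol cleavage on warming. The fallback sets out from 6 and comes back at 10, forming the same bond under reagent control. Acid 6 would be activated as its pivaloyl mixed anhydride (t-BuCOCl, Et3N, THF, -20 °C) and coupled with lithiated (R)-4-benzyl-1,3-oxazolidin-2-one to give the N-acyloxazolidinone F1. Its sodium (Z)-enolate (NaN(SiMe3)2, THF, -78 °C) would be benzylated by 2 on the face opposite the benzyl group of the auxiliary (Evans alkylation) to give the alkylated imide F2. LiAlH4 (THF, 0 °C) would then reduce the imide and the dioxolanone carbonyl together, releasing the auxiliary and the tert-butyl acetal carbon and giving triol 10 directly.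

Step 4. Opening of the hindered acylal by the weakly nucleophilic secondary alcohol may stall, or prolonged heating in acid may start to remove the benzyl ether. The fallback sets out from 6 and comes back at 7. Saponification of the acylal (LiOH, THF–H2O, rt, then acidification) would give the diacid F3, and O-alkylation of its dicarboxylate (Cs2CO3, 2-iodopropane, DMF, 40 °C) would give diester 7 without strong acid.

Step 3. SN2 attack of the hindered dioxolanone enolate may be slow, so that the enolate fragments with loss of pivalaldehyde before it is alkylated, or the electron-rich benzylic bromide may decompose. The fallback sets out from 1 and 4 and comes back at 6. Alcohol 1 would be oxidised (MnO2, CH2Cl2, rt) to the aldehyde F4. Dianion 5, made from 4 as before, would add to F4 in an aldol addition anti to the tert-butyl group to give the benzylic carbinol F5 (both carbinol epimers, of no consequence). Ionic deoxygenation of this electron-rich benzylic alcohol (Et3SiH, CF3CO2H, CH2Cl2, 0 °C) would give 6.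

Further compounds
F1 | step 5 | (4R)-4-benzyl-3-{2-[(2S,4S)-4-[4-(benzyloxy)-3-methoxybenzyl]-2-tert-butyl-5-oxo-1,3-dioxolan-4-yl]acetyl}-1,3-oxazolidin-2-one | O=C(C[C@]1(Cc2ccc(OCc3ccccc3)c(OC)c2)O[C@H](C(C)(C)C)OC1=O)N1[C@H](Cc2ccccc2)COC1=O
F2 | step 5 | (4R)-4-benzyl-3-{(2R)-3-[4-(benzyloxy)-3-methoxyphenyl]-2-[(2S,4S)-4-[4-(benzyloxy)-3-methoxybenzyl]-2-tert-butyl-5-oxo-1,3-dioxolan-4-yl]propanoyl}-1,3-oxazolidin-2-one | O=C([C@H](Cc2ccc(OCc3ccccc3)c(OC)c2)[C@]1(Cc2ccc(OCc3ccccc3)c(OC)c2)O[C@H](C(C)(C)C)OC1=O)N1[C@H](Cc2ccccc2)COC1=O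
F3 | step 4 | (2S)-2-[4-(benzyloxy)-3-methoxybenzyl]-2-hydroxybutanedioic acid | OC(=O)C[C@@](Cc1ccc(OCc2ccccc2)c(OC)c1)(C(=O)O)O
F4 | step 3 | 4-(benzyloxy)-3-methoxybenzaldehyde | COc1cc(C=O)ccc1OCc1ccccc1
F5 | step 3 | 2-[(2S,4R)-4-{[4-(benzyloxy)-3-methoxyphenyl](hydroxy)methyl}-2-tert-butyl-5-oxo-1,3-dioxolan-4-yl]acetic acid (carbinol centre as both epimers) | OC(=O)C[C@]1(C(O)c2ccc(OCc3ccccc3)c(OC)c2)O[C@H](C(C)(C)C)OC1=O
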